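## The problem

The target 22 is a 2-aryl-3-aroylbenzofuran whose benzo ring is substituted at every carbon except C5: hydroxyls at C4 and C6, a 2-(4-hydroxyphenyl)acryloyl ketone at C7, a 2,4-dihydroxybenzoyl group at C3 and a 4-hydroxyphenyl group at C2. There is no stereocentre and no stereogenic double bond, so the whole difficulty is regiochemical: five different substituents must be placed on the bicyclic core without ambiguity. Six phenols have to be masked through electrophilic and basic C–C bond formations and released at the end. The fragile element is the terminal C=CH2 enone of the C7 ketone: it accepts halide, amines and thiols in conjugate fashion, hydrogenation would reduce it, and under base the neighbouring C6 hydroxyl adds to the methylene carbon and closes a chromanone (isoflavanone) ring. Both ketones (at C3 and at C7) are flanked by two ortho substituents and must be made by acylation at crowded, electron-rich carbons. The enabling feature is the benzo ring (C3a, C4–C7, C7a): it shows the resorcinol pattern O at C4, H at C5, O at C6, and C7 can first be a CH. The run C4–C5–C6–C7 can therefore be laid between the furan carbons C3a and C7a, with C4 as a ketene carbon, C5 and C6 as the two carbons of an alkoxyalkyne and C7 as a former diazo carbon.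

## Retrosynthesis

**22 ⇒ 21.** The six O–alkyl bonds are cut (five O–CH3 and the O–CH2CH3 at O6). Alkyl ethers are preferred to benzyl ethers, whose hydrogenolysis would reduce the C=CH2 bond. They are also preferred to esters or silyl ethers, which would not pass the Lewis-acid acylations and whose basic removal would invite O6 to close onto the enone. Precursor 21 has no acidic proton and no free O6, so it can be handled freely. The forward step must cleave six aryl ethers with a Lewis acid without adding anything to the enone; after the key step it is the step that needs most care.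

**21 ⇒ 19.** The Cα=CH2 bond is cut. Bringing in the intact 2-arylacryloyl unit by acylation is rejected because such an electrophile would undergo conjugate addition or polymerise under Lewis acid. Deoxybenzoin 19 has a single enolisable CH2, so the forward reaction is one mono-methylenation with elimination.

**19 ⇒ 17 + 18.** The C7–C(=O) bond is cut. Cutting C(=O)–CH2 instead would need a C7 aldehyde, a benzyl nucleophile and an oxidation, which is kept in reserve. The cut removes ten heavy atoms as the commercial acid chloride 18. The forward acylation must go to C7 and not to C5 or to the two other alkoxyarene rings of 17.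

**17 ⇒ 14 + 15 (through 16).** The bond between the C3 carbonyl and the resorcinol-type ring is cut, not the C3–C(=O) bond. A C3-unsubstituted 4,6-dialkoxybenzofuran would be acylated on its benzo ring first. A diaryl ketone installed at the furan stage would add a second chromophore to the photochemical step. Acid 14 and commercial 15 are far simpler than 17. The forward acylation must occur at C4 of 15, which writes the 2,4-dioxygenation pattern.

**14 ⇒ 13 ⇒ 12.** Only heteroatom bonds change: the ester O–CH3 bond (hydrolysis) and the O4–CH3 bond. O4 is capped as a methyl ether because it must not be acylated during carboxyl activation and because methyl leaves with the other ethers at the end.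

**12 ⇒ 7 + 8.** Four ring bonds are cut: C7a–C7, C6–C7, C4–C5 and C3a–C4. The neighbouring option, annulating a furan onto a phloroglucinol derivative, leaves O4/O6 and C5/C7 to be told apart by weak biases. Here every benzo-ring atom has a defined origin. The precursor falls from a bicyclic, tetrasubstituted benzo ring to the monocyclic furan 7 and the two-carbon alkyne 8. The forward reaction must be regioselective in the cycloaddition and in the ring closure.

**7 ⇒ 5 ⇒ 4.** The C=N2 bond is cut (diazo transfer to a methyl ketone), then the bond from furan C5 to the acetyl carbon. The alternative through a furan-5-carbonyl chloride would need a separate carboxylation and a diazoalkane reagent. The forward steps require acetylation at C5 only and enolate formation at the methyl ketone only; the C3 ester has no α-hydrogen.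

**4 ⇒ 1 + 2.** The furan bonds C3–C4 and O1–C5 are cut. Both partners are commercial, and since both carbons of 2 end as CH groups, only one furan can result.

## Roads not taken

**Alternative 1:** The furan is cut at O1–C2, at the C3–carbonyl bond and at the carbonyl–aryl bond, on an isoflavone core. The commercial isoflavone A4, biochanin A, supplies that core: its pyranone ring already holds the C7 carbonyl, its aryl group and the future O6. Starting from A4, 7-O-methylation, C6 iodination and alkynylation would give the 5-hydroxy-6-alkynyl isoflavone A2. This would react with 1-iodo-2,4-dimethoxybenzene A3 and a zerovalent palladium catalyst such as Pd(PPh3)4 under carbonylative conditions. The aroylpalladium species would trigger attack of the 5-phenoxide on the alkyne and give the furo-fused isoflavone A1.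

- Merits: three components are joined in one step, the furan arrives with both its aryl and its aroyl group, no Friedel–Crafts regiochemistry arises at C7, and A1 is reached from A4 in fewer steps than the comparable hexaether 21.
- Weak points before the key step: halogenation must be steered to C6 and not C8. The 5-hydroxyl is tied to the C4 carbonyl by a hydrogen bond and is a poor nucleophile. Non-carbonylative arylation and plain cycloisomerisation compete.
- Decisive weak point: A1 is an isoflavone. Its C2 has to become the exocyclic methylene and its ring oxygen the free O6. That needs conjugate reduction next to a diaryl ketone and then a ring opening that runs against the spontaneous closure of exactly this enone–phenol pair. Degrading the pyranone ring and re-methylenating would end in the chosen endgame with extra steps.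
- Comparison: this road is shorter and more convergent up to the protected stage. The chosen plan offers regiochemistry fixed by connectivity and a side chain that is built in the open form and never has to be opened.

**Alternative 2:** The C7–carbonyl and carbonyl–Cα bonds are cut together. The 7-iodobenzofuran A6 and the 1-arylvinylstannane A7 would be joined by zerovalent palladium under carbonylative Stille conditions to give the hexa-O-methyl ether A5.

- Merits: the enone arrives with its methylene in place, under neutral conditions, without a Lewis acid near the ortho ethers and without enolate chemistry. In step count it matches steps 8 and 9 (iodination plus coupling), and the enone is arguably made more gently.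
- Weak points: the iodide of A6 sits between an alkoxy group and the furan oxygen on an electron-rich ring, so oxidative addition and acyl formation are slow and direct coupling without carbonyl insertion competes. α-Substituted vinylstannanes such as A7 transmetalate sluggishly. Stoichiometric tin is used. The regioselective iodination at C7 raises the same C5/C7 question as the acylation.
- Scope: it says nothing about how the benzofuran core is made and ends with the same deprotection in the presence of the enone.
- Comparison: the chosen plan relies on well-tried acylation and methylenation of deoxybenzoins and places the key step where the regiochemical problem lies, in the ring construction. This coupling remains a possible replacement for steps 8 and 9.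

**Alternative 3:** The furan is cut at O1–C7a and C3–C3a. A fluoride source would release 3,5-dimethoxybenzyne A11 from the silyl triflate A10. The ketone enolate oxygen of the iodonium ylide A9 (one step from 1) would add to the aryne carbon remote from the neighbouring methoxyl, and the aryl anion would then close onto the ylide carbon to give ester A8, the dimethyl analogue of 13.

- Merits: one convergent step replaces the five linear steps to 13, and it needs neither light nor a diazo compound. To the common ester stage this road is better in convergence and in longest linear sequence.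
- Weak points: A10 is not a catalogue compound and needs a short sequence of its own, so the total count is similar. The ylide A9 is ambident (C-arylation versus O-attack, ketone versus ester oxygen). The regiochemistry rests on a selectivity, however reliable the bias of 3-alkoxyarynes.
- Comparison: the chosen plan uses only commercial inputs, has a benzo-ring pattern dictated by atom connectivity, and delivers O4 and O6 differentiated (free hydroxyl versus ethyl ether). From the ester stage onward the two roads are identical.

Key step: step 4

Assumption: 2 is used as its commercial aqueous solution and 8 as its commercial hexane solution. The target has no stereocentre, and the racemic centres of 3, 10 and 20 disappear in the flask in which they form.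

## Route

Step 1
Reactants: 1 methyl 3-(4-methoxyphenyl)-3-oxopropanoate; 2 chloroacetaldehyde
Product: 4 methyl 2-(4-methoxyphenyl)furan-3-carboxylate, via hydroxydihydrofuran 3 (not isolated)
Conditions: pyridine, H2O, rt → 50 °C; then 1 M HCl
Reagents that add atoms: none
Why: Feist–Benary furan synthesis: the ketoester enolate adds to the aldehyde of 2, the enol oxygen displaces chloride to give 3, and loss of water aromatises the ring. Both carbons of 2 end as CH, so the 2-aryl-3-ester furan with free C4 and C5 is the only possible product.

Step 2
Reactants: 4 methyl 2-(4-methoxyphenyl)furan-3-carboxylate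
Product: 5 methyl 5-acetyl-2-(4-methoxyphenyl)furan-3-carboxylate
Conditions: Ac2O, BF3·OEt2 (cat.), CH2Cl2, 0 °C → rt
Reagents that add atoms: acetic anhydride, CC(=O)OC(C)=O
Why: Friedel–Crafts acetylation at the free α-carbon C5 of the furan, whose σ-complex is stabilised by the ring oxygen and by the 4-methoxyphenyl group at C2, while the C3 ester is not conjugated with the developing charge. The anisole ring and the β-carbon C4 are far less nucleophilic.

Step 3
Reactants: 5 methyl 5-acetyl-2-(4-methoxyphenyl)furan-3-carboxylate
Product: 7 methyl 5-(2-diazoacetyl)-2-(4-methoxyphenyl)furan-3-carboxylate, via trifluoroacetyl diketone 6 (not isolated)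
Conditions: LiN(SiMe3)2, THF, −78 °C; CF3CO2CH2CF3; aq. HCl; then MsN3, Et3N, H2O, MeCN, rt
Reagents that add atoms: 2,2,2-trifluoroethyl trifluoroacetate, O=C(OCC(F)(F)F)C(F)(F)F (atoms kept only in 6); methanesulfonyl azide, CS(=O)(=O)N=[N+]=[N-]
Why: Detrifluoroacetylative diazo transfer: the methyl ketone is the only enolisable site, Claisen trifluoroacetylation gives 6, and its activated methylene takes the diazo group from the sulfonyl azide while the trifluoroacetyl group leaves as the acylsulfonamide. The method is established for aryl methyl ketones and needs no diazoalkane.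

Step 4
Reactants: 7 methyl 5-(2-diazoacetyl)-2-(4-methoxyphenyl)furan-3-carboxylate; 8 ethoxyacetylene
Product: 12 methyl 6-ethoxy-4-hydroxy-2-(4-methoxyphenyl)-1-benzofuran-3-carboxylate, via furylketene 9 (not isolated), via ethoxycyclobutenone 10 (not isolated), via dienylketene 11 (not isolated)
Conditions: hν (medium-pressure Hg lamp, Pyrex), ClCH2CH2Cl, rt; then 80 °C, sealed tube
Reagents that add atoms: none
Why: Light expels N2 from 7 and the furyl group shifts to the carbene carbon (photochemical Wolff rearrangement), which makes C7a–C7 and gives furylketene 9. The ynol ether 8 is polarised so that its CH carbon is nucleophilic: it bonds to the ketene carbonyl carbon (C4–C5) while the ethoxy-bearing carbon bonds to the ketene α-carbon (C6–C7), a regioselective [2+2] cycloaddition that gives 10. Four-electron electrocyclic opening of 10, driven by light or by the final heating and reversible for the unproductive isomer, gives dienylketene 11. The benzo ring then closes by a six-electron disrotatory electrocyclisation of the ketene carbon onto furan C4, forming C3a–C4, and a proton shift aromatises the new ring to phenol 12. The closest known reaction type is the second-generation Danheiser benzannulation of aryl and heteroaryl α-diazo ketones with alkoxy- or siloxyalkynes. No stereocentre is created. The step needs regiocontrol in the cycloaddition, secured by the polarity of 8, and site control in the closure, secured because C4 is the only unsubstituted furan carbon and the only one next to the ketene-bearing C5; the C3 group is an ester and not a diaryl ketone, so no second chromophore competes for the light.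

Step 5
Reactants: 12 methyl 6-ethoxy-4-hydroxy-2-(4-methoxyphenyl)-1-benzofuran-3-carboxylate
Product: 13 methyl 6-ethoxy-4-methoxy-2-(4-methoxyphenyl)-1-benzofuran-3-carboxylate
Conditions: MeI, K2CO3, DMF, 40 °C
Reagents that add atoms: iodomethane, CI
Why: Williamson O-methylation of the hydrogen-bonded phenol. Capping O4 keeps it from being acylated in steps 7 and 8, and the methyl group is removed with the other ethers in step 10.

Step 6
Reactants: 13 methyl 6-ethoxy-4-methoxy-2-(4-methoxyphenyl)-1-benzofuran-3-carboxylate
Product: 14 6-ethoxy-4-methoxy-2-(4-methoxyphenyl)-1-benzofuran-3-carboxylic acid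
Conditions: KOH, EtOH/H2O, 80 °C; then 1 M HCl
Reagents that add atoms: potassium hydroxide, [K+].[OH-]
Why: Saponification of a hindered, non-enolisable aryl ester under forcing alkaline conditions. Aryl ethers and the benzofuran nucleus are inert to hydroxide.

Step 7
Reactants: 14 6-ethoxy-4-methoxy-2-(4-methoxyphenyl)-1-benzofuran-3-carboxylic acid; 15 1,3-dimethoxybenzene
Product: 17 (2,4-dimethoxyphenyl)[6-ethoxy-4-methoxy-2-(4-methoxyphenyl)-1-benzofuran-3-yl]methanone, via acid chloride 16 (not isolated)
Conditions: (COCl)2, DMF (cat.), CH2Cl2, 0 °C → rt; then 15 (excess), SnCl4, CH2Cl2, 0 °C; aq. HCl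
Reagents that add atoms: oxalyl chloride, O=C(Cl)C(=O)Cl (chlorine kept only in 16)
Why: Acid chloride formation followed by Friedel–Crafts acylation; 15 reacts at C4, para to one methoxyl and ortho to the other, which sets the 2,4-dioxygenation of the aroyl ring. An excess of 15 outcompetes acylation of the benzofuran by its own acid chloride, and SnCl4 is mild enough to leave the ortho ethers intact.

Step 8
Reactants: 17 (2,4-dimethoxyphenyl)[6-ethoxy-4-methoxy-2-(4-methoxyphenyl)-1-benzofuran-3-yl]methanone; 18 (4-methoxyphenyl)acetyl chloride
Product: 19 1-[3-(2,4-dimethoxybenzoyl)-6-ethoxy-4-methoxy-2-(4-methoxyphenyl)-1-benzofuran-7-yl]-2-(4-methoxyphenyl)ethan-1-one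
Conditions: SnCl4, CH2Cl2, −20 → 0 °C; aq. HCl
Reagents that add atoms: none
Why: Friedel–Crafts acylation on the most electron-rich ring of 17, the benzo ring with three oxygen donors and no conjugated acceptor. C7 is para to the C4 methoxyl and lies between the C6 ethoxyl and the tied-back ring oxygen, whereas C5 lies between two alkoxy groups and is further shielded because the C3 aroyl group turns the C4 methoxyl toward it. Electrophilic substitution at C7 is the known preference of 4,6-dialkoxybenzofurans.

Step 9
Reactants: 19 1-[3-(2,4-dimethoxybenzoyl)-6-ethoxy-4-methoxy-2-(4-methoxyphenyl)-1-benzofuran-7-yl]-2-(4-methoxyphenyl)ethan-1-one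
Product: 21 1-[3-(2,4-dimethoxybenzoyl)-6-ethoxy-4-methoxy-2-(4-methoxyphenyl)-1-benzofuran-7-yl]-2-(4-methoxyphenyl)prop-2-en-1-one, via Mannich base 20 (not isolated)
Conditions: (Me2N)2CH2, Ac2O, DMF, 60 °C
Reagents that add atoms: bis(dimethylamino)methane, CN(C)CN(C)C
Why: Mannich methylenation of a deoxybenzoin: the iminium acetate formed from the aminal and Ac2O is attacked by the enol of the only enolisable ketone, and the doubly activated α-proton of 20 allows β-elimination of dimethylamine. With all six oxygens alkylated, no phenol can add to the new enone.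

Step 10
Reactants: 21 1-[3-(2,4-dimethoxybenzoyl)-6-ethoxy-4-methoxy-2-(4-methoxyphenyl)-1-benzofuran-7-yl]-2-(4-methoxyphenyl)prop-2-en-1-one
Product: 22 1-[3-(2,4-dihydroxybenzoyl)-4,6-dihydroxy-2-(4-hydroxyphenyl)-1-benzofuran-7-yl]-2-(4-hydroxyphenyl)prop-2-en-1-one (CNP0181958.0)
Conditions: BBr3 (excess), CH2Cl2, −78 → 0 °C; then ice, aq. NaH2PO4
Reagents that add atoms: none
Why: Lewis-acid ether cleavage: BBr3 binds each ether oxygen and bromide removes methyl or ethyl by SN2 displacement, the chelated ethers ortho to the two ketones going first. During the reaction O6 is held as a borate and cannot add to the enone, and the cold, weakly acidic quench avoids the base that would close the chromanone ring.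

## Compound list

1 | methyl 3-(4-methoxyphenyl)-3-oxopropanoate | COC(=O)CC(=O)c1ccc(OC)cc1 | starting material
2 | chloroacetaldehyde | O=CCCl | starting material
3 | methyl 4-hydroxy-2-(4-methoxyphenyl)-4,5-dihydrofuran-3-carboxylate (racemic) | COC(=O)C1=C(c2ccc(OC)cc2)OCC1O | intermediate
4 | methyl 2-(4-methoxyphenyl)furan-3-carboxylate | COC(=O)c1ccoc1-c1ccc(OC)cc1 | intermediate
5 | methyl 5-acetyl-2-(4-methoxyphenyl)furan-3-carboxylate | COC(=O)c1cc(C(C)=O)oc1-c1ccc(OC)cc1 | intermediate
6 | methyl 2-(4-methoxyphenyl)-5-(4,4,4-trifluoro-3-oxobutanoyl)furan-3-carboxylate | COC(=O)c1cc(C(=O)CC(=O)C(F)(F)F)oc1-c1ccc(OC)cc1 | intermediate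
7 | methyl 5-(2-diazoacetyl)-2-(4-methoxyphenyl)furan-3-carboxylate | COC(=O)c1cc(C(=O)C=[N+]=[N-])oc1-c1ccc(OC)cc1 | intermediate
8 | ethoxyacetylene | C#COCC | starting material
9 | methyl 2-(4-methoxyphenyl)-5-(2-oxoethenyl)furan-3-carboxylate | COC(=O)c1cc(C=C=O)oc1-c1ccc(OC)cc1 | intermediate
10 | methyl 5-(2-ethoxy-4-oxocyclobut-2-en-1-yl)-2-(4-methoxyphenyl)furan-3-carboxylate (racemic) | CCOC1=CC(=O)C1c1cc(C(=O)OC)c(-c2ccc(OC)cc2)o1 | intermediate
11 | methyl 5-[(1E)-2-ethoxy-4-oxobuta-1,3-dien-1-yl]-2-(4-methoxyphenyl)furan-3-carboxylate | CCO/C(C=C=O)=C/c1cc(C(=O)OC)c(-c2ccc(OC)cc2)o1 | intermediate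
12 | methyl 6-ethoxy-4-hydroxy-2-(4-methoxyphenyl)-1-benzofuran-3-carboxylate | CCOc1cc(O)c2c(C(=O)OC)c(-c3ccc(OC)cc3)oc2c1 | intermediate
13 | methyl 6-ethoxy-4-methoxy-2-(4-methoxyphenyl)-1-benzofuran-3-carboxylate | CCOc1cc(OC)c2c(C(=O)OC)c(-c3ccc(OC)cc3)oc2c1 | intermediate
14 | 6-ethoxy-4-methoxy-2-(4-methoxyphenyl)-1-benzofuran-3-carboxylic acid | CCOc1cc(OC)c2c(C(=O)O)c(-c3ccc(OC)cc3)oc2c1 | intermediate
15 | 1,3-dimethoxybenzene | COc1cccc(OC)c1 | starting material
16 | 6-ethoxy-4-methoxy-2-(4-methoxyphenyl)-1-benzofuran-3-carbonyl chloride | CCOc1cc(OC)c2c(C(=O)Cl)c(-c3ccc(OC)cc3)oc2c1 | intermediate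
17 | (2,4-dimethoxyphenyl)[6-ethoxy-4-methoxy-2-(4-methoxyphenyl)-1-benzofuran-3-yl]methanone | CCOc1cc(OC)c2c(C(=O)c3ccc(OC)cc3OC)c(-c3ccc(OC)cc3)oc2c1 | intermediate
18 | (4-methoxyphenyl)acetyl chloride | COc1ccc(CC(=O)Cl)cc1 | starting material
19 | 1-[3-(2,4-dimethoxybenzoyl)-6-ethoxy-4-methoxy-2-(4-methoxyphenyl)-1-benzofuran-7-yl]-2-(4-methoxyphenyl)ethan-1-one | CCOc1cc(OC)c2c(C(=O)c3ccc(OC)cc3OC)c(-c3ccc(OC)cc3)oc2c1C(=O)Cc1ccc(OC)cc1 | intermediate
20 | 1-[3-(2,4-dimethoxybenzoyl)-6-ethoxy-4-methoxy-2-(4-methoxyphenyl)-1-benzofuran-7-yl]-3-(dimethylamino)-2-(4-methoxyphenyl)propan-1-one (racemic) | CCOc1cc(OC)c2c(C(=O)c3ccc(OC)cc3OC)c(-c3ccc(OC)cc3)oc2c1C(=O)C(CN(C)C)c1ccc(OC)cc1 | intermediate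
21 | 1-[3-(2,4-dimethoxybenzoyl)-6-ethoxy-4-methoxy-2-(4-methoxyphenyl)-1-benzofuran-7-yl]-2-(4-methoxyphenyl)prop-2-en-1-one | C=C(C(=O)c1c(OCC)cc(OC)c2c(C(=O)c3ccc(OC)cc3OC)c(-c3ccc(OC)cc3)oc12)c1ccc(OC)cc1 | intermediate
22 | 1-[3-(2,4-dihydroxybenzoyl)-4,6-dihydroxy-2-(4-hydroxyphenyl)-1-benzofuran-7-yl]-2-(4-hydroxyphenyl)prop-2-en-1-one | C=C(C(=O)c1c(O)cc(O)c2c(C(=O)c3ccc(O)cc3O)c(-c3ccc(O)cc3)oc12)c1ccc(O)cc1 | target

## Step count and least certain steps

Total step count: 10. Longest linear sequence: 10 steps (1 → 22); 2, 8, 15 and 18 enter as purchased materials.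

**Step 4 (key step).** The ketene may be intercepted before it finds the alkyne: it can acylate the phenol that is being formed or dimerise. The conjugated furan chromophores of substrate and product may also be degraded by prolonged irradiation, and the cyclobutenone may open incompletely. The fallback generates the same ketene in the dark. It sets out from 7: PhCO2Ag (cat.) and Et3N in aqueous dioxane would bring about the Wolff rearrangement and trap the ketene with water as 2-[4-(methoxycarbonyl)-5-(4-methoxyphenyl)furan-2-yl]acetic acid F1. (COCl)2 with catalytic DMF would convert F1 into methyl 5-(2-chloro-2-oxoethyl)-2-(4-methoxyphenyl)furan-3-carboxylate F2. Slow addition of Et3N to F2 and 8 in toluene would release 9 by dehydrochlorination, 9 would add to 8 to give 10, and heating at 80–110 °C would carry 10 through 11 to 12, where the route is rejoined.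

**Step 10.** Bromide, or HBr formed at the quench, may add to the boron-activated terminal enone. Any base used to reverse that addition, or met during work-up and chromatography, may let O6 add to the methylene carbon and close the chromanone ring. The fallback takes the ethers off before the enone exists. It sets out from 19: BBr3 in CH2Cl2 would give 1-[3-(2,4-dihydroxybenzoyl)-4,6-dihydroxy-2-(4-hydroxyphenyl)-1-benzofuran-7-yl]-2-(4-hydroxyphenyl)ethan-1-one F3. TBSCl, imidazole and DMAP in DMF would then give its hexakis(tert-butyldimethylsilyl) ether F4. (Me2N)2CH2 and Ac2O would give, through the silylated Mannich base F5, the hexakis(tert-butyldimethylsilyl) ether of the target F6. HF·pyridine in THF would finally remove the six silyl groups under acidic, non-nucleophilic conditions and return the route at 22.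

**Step 8.** Acylation may be poorly site-selective (C5 of the benzo ring or the dimethoxybenzoyl ring). The Lewis acid may also cleave the C6 ethyl ether once the ortho ketone is in place, which would expose O6 to the enone in step 9. The fallback replaces the acylation by a formylation and a carbonyl addition. It sets out from 17: Vilsmeier–Haack formylation (POCl3, DMF), the mildest and most selective electrophilic substitution of dialkoxybenzofurans, would give 3-(2,4-dimethoxybenzoyl)-6-ethoxy-4-methoxy-2-(4-methoxyphenyl)-1-benzofuran-7-carbaldehyde F7. 4-MeOC6H4CH2MgCl in THF at −78 °C would add to the aldehyde in preference to the hindered, electron-rich diaryl ketone and give (2,4-dimethoxyphenyl){6-ethoxy-7-[1-hydroxy-2-(4-methoxyphenyl)ethyl]-4-methoxy-2-(4-methoxyphenyl)-1-benzofuran-3-yl}methanone F8. Dess–Martin periodinane would oxidise F8 to 19, where the route is rejoined.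

**Step 7.** The acylium ion from 16 is stabilised by the furan oxygen and crowded by the C2 aryl and C4 methoxyl groups, so the acylation may be sluggish. Self-acylation of the benzofuran and Lewis-acid cleavage of an ortho methyl ether may then take over. The fallback reverses the polarity of the bond formation. It sets out from 14, through 16 made as in step 7: MeNHOMe·HCl and Et3N would give 6-ethoxy-N,4-dimethoxy-2-(4-methoxyphenyl)-N-methyl-1-benzofuran-3-carboxamide F9. 2,4-Dimethoxyphenyllithium F10, made from 1-bromo-2,4-dimethoxybenzene and n-BuLi in THF at −78 °C, would add once to F9 and give 17 after aqueous NH4Cl, where the route is rejoined.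

## Further compounds

F1 | step 4 | 2-[4-(methoxycarbonyl)-5-(4-methoxyphenyl)furan-2-yl]acetic acid | COC(=O)c1cc(CC(=O)O)oc1-c1ccc(OC)cc1
F2 | step 4 | methyl 5-(2-chloro-2-oxoethyl)-2-(4-methoxyphenyl)furan-3-carboxylate | COC(=O)c1cc(CC(=O)Cl)oc1-c1ccc(OC)cc1
F3 | step 10 | 1-[3-(2,4-dihydroxybenzoyl)-4,6-dihydroxy-2-(4-hydroxyphenyl)-1-benzofuran-7-yl]-2-(4-hydroxyphenyl)ethan-1-one | O=C(Cc1ccc(O)cc1)c1c(O)cc(O)c2c(C(=O)c3ccc(O)cc3O)c(-c3ccc(O)cc3)oc12
F4 | step 10 | hexakis(tert-butyldimethylsilyl) ether of F3 | O=C(Cc1ccc(O[Si](C)(C)C(C)(C)C)cc1)c1c(O[Si](C)(C)C(C)(C)C)cc(O[Si](C)(C)C(C)(C)C)c2c(C(=O)c3ccc(O[Si](C)(C)C(C)(C)C)cc3O[Si](C)(C)C(C)(C)C)c(-c3ccc(O[Si](C)(C)C(C)(C)C)cc3)oc12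
F5 | step 10 | 3-(dimethylamino) Mannich base of F4 (racemic) | O=C(C(CN(C)C)c1ccc(O[Si](C)(C)C(C)(C)C)cc1)c1c(O[Si](C)(C)C(C)(C)C)cc(O[Si](C)(C)C(C)(C)C)c2c(C(=O)c3ccc(O[Si](C)(C)C(C)(C)C)cc3O[Si](C)(C)C(C)(C)C)c(-c3ccc(O[Si](C)(C)C(C)(C)C)cc3)oc12
F6 | step 10 | hexakis(tert-butyldimethylsilyl) ether of 22 | C=C(C(=O)c1c(O[Si](C)(C)C(C)(C)C)cc(O[Si](C)(C)C(C)(C)C)c2c(C(=O)c3ccc(O[Si](C)(C)C(C)(C)C)cc3O[Si](C)(C)C(C)(C)C)c(-c3ccc(O[Si](C)(C)C(C)(C)C)cc3)oc12)c1ccc(O[Si](C)(C)C(C)(C)C)cc1
F7 | step 8 | 3-(2,4-dimethoxybenzoyl)-6-ethoxy-4-methoxy-2-(4-methoxyphenyl)-1-benzofuran-7-carbaldehyde | CCOc1cc(OC)c2c(C(=O)c3ccc(OC)cc3OC)c(-c3ccc(OC)cc3)oc2c1C=O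
F8 | step 8 | (2,4-dimethoxyphenyl){6-ethoxy-7-[1-hydroxy-2-(4-methoxyphenyl)ethyl]-4-methoxy-2-(4-methoxyphenyl)-1-benzofuran-3-yl}methanone (racemic) | CCOc1cc(OC)c2c(C(=O)c3ccc(OC)cc3OC)c(-c3ccc(OC)cc3)oc2c1C(O)Cc1ccc(OC)cc1
F9 | step 7 | 6-ethoxy-N,4-dimethoxy-2-(4-methoxyphenyl)-N-methyl-1-benzofuran-3-carboxamide | CCOc1cc(OC)c2c(C(=O)N(C)OC)c(-c3ccc(OC)cc3)oc2c1
F10 | step 7 | 2,4-dimethoxyphenyllithium | [Li]c1ccc(OC)cc1OC
A1 | alternative 1 | furo-fused isoflavone: 3-(2,4-dimethoxybenzoyl)furan bearing 2-(4-methoxyphenyl), fused through O5 and C6 of 7-methoxy-3-(4-methoxyphenyl)chromen-4-one | COc1ccc(cc1)-c2coc3cc(OC)c4c(oc(-c5ccc(OC)cc5)c4C(=O)c6ccc(OC)cc6OC)c3c2=O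
A2 | alternative 1 | 5-hydroxy-7-methoxy-3-(4-methoxyphenyl)-6-[(4-methoxyphenyl)ethynyl]-4H-chromen-4-one | COc1ccc(cc1)-c1coc2cc(OC)c(C#Cc3ccc(OC)cc3)c(O)c2c1=O
A3 | alternative 1 | 1-iodo-2,4-dimethoxybenzene | COc1ccc(I)c(OC)c1
A4 | alternative 1 | biochanin A, 5,7-dihydroxy-3-(4-methoxyphenyl)-4H-chromen-4-one | COc1ccc(cc1)-c1coc2cc(O)cc(O)c2c1=O
A5 | alternative 2 | 1-[3-(2,4-dimethoxybenzoyl)-4,6-dimethoxy-2-(4-methoxyphenyl)-1-benzofuran-7-yl]-2-(4-methoxyphenyl)prop-2-en-1-one | C=C(C(=O)c1c(OC)cc(OC)c2c(C(=O)c3ccc(OC)cc3OC)c(-c3ccc(OC)cc3)oc12)c1ccc(OC)cc1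
A6 | alternative 2 | (2,4-dimethoxyphenyl)[7-iodo-4,6-dimethoxy-2-(4-methoxyphenyl)-1-benzofuran-3-yl]methanone | COc1cc(OC)c2c(C(=O)c3ccc(OC)cc3OC)c(-c3ccc(OC)cc3)oc2c1I
A7 | alternative 2 | tributyl[1-(4-methoxyphenyl)ethenyl]stannane | CCCC[Sn](CCCC)(CCCC)C(=C)c1ccc(OC)cc1
A8 | alternative 3 | methyl 4,6-dimethoxy-2-(4-methoxyphenyl)-1-benzofuran-3-carboxylate | COC(=O)c1c(-c2ccc(OC)cc2)oc3cc(OC)cc(OC)c13
A9 | alternative 3 | phenyliodonium ylide of methyl 3-(4-methoxyphenyl)-3-oxopropanoate | COC(=O)[C-]([I+]c1ccccc1)C(=O)c1ccc(OC)cc1
A10 | alternative 3 | 3,5-dimethoxy-2-(trimethylsilyl)phenyl trifluoromethanesulfonate | COc1cc(OC)c([Si](C)(C)C)c(OS(=O)(=O)C(F)(F)F)c1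
A11 | alternative 3 | 3,5-dimethoxybenzyne | COC1=CC(OC)=CC#C1
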